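**Plan**
Numbering (eudesmane): C3 angelate carbon, C4=C15, C5 carbinol, C7 with acrylate C11–C13, C8 acetate carbon, C10 with methyl C14. α is the face opposite to C14.
Cuts, in retrosynthetic order: O3–angeloyl, O8–acetyl and the ester O–CH3 (C12 re-closed on O8 as the cis γ-lactone), C11=C13, O–C5 (back to the Δ4 olefin), then C9–C10 (ring B), C8–C9 and C6–C7.
Enabling feature: ring A (C1–C5, C10) has oxygen on C3, carbon C15 on C4, the ring-B carbon C6 on C5, and methyl C14 on C10 para to C3. It is a reduced 3-alkyl-2,4-dimethylphenol, so quaternary C10 can be made by para-alkylation of that phenol by C9.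
Forward: ring A is bought as an arene. C6–C7 (benzylation of a succinate imide) and C8–C9 (diazoketone) build the chain, and ring B closes by dearomatization. The lactone is a temporary third ring that carries C8/C12 through the ring-A work, receives C13 and is opened at the end.
Stereochemistry: C7 comes from an Evans auxiliary, and C7 sets C10 in the ring closure. The 10β-methyl then steers hydride to C8 and singlet oxygen to C5 from the α face, and axial hydride delivery sets C3.

Key step: step 11

Remark: C11 of the aminomethyl lactone and of its methiodide is a mixture of epimers and is written without configuration, because it becomes sp2 in the following step.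

Step 1
Reactants: 1 2,6-dimethylbenzoic acid
Product: 2 3-bromo-2,6-dimethylbenzoic acid
Conditions: NBS (1 equiv), CF3CO2H, cat. H2SO4, rt, dark
Reagents that add atoms: N-bromosuccinimide, O=C1CCC(=O)N1Br
Why: Electrophilic aromatic bromination in which both methyl groups (ortho/para) and the carboxyl group (meta) direct to the two equivalent positions C3/C5, while one equivalent of NBS in strong acid in the dark avoids benzylic and double bromination.

Step 2
Reactants: 2 3-bromo-2,6-dimethylbenzoic acid
Product: 3 3-hydroxy-2,6-dimethylbenzoic acid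
Conditions: Cu(acac)2 (cat.), N,N'-bis(4-hydroxy-2,6-dimethylphenyl)oxalamide (cat.), LiOH·H2O, DMSO/H2O, 80 °C; then aq HCl
Reagents that add atoms: lithium hydroxide, [Li+].[OH-]
Why: Copper-catalysed Ullmann-type hydroxylation of an aryl bromide tolerates a carboxylate and one ortho methyl group and replaces bromine by hydroxide at the same carbon.

Step 3
Reactants: 3 3-hydroxy-2,6-dimethylbenzoic acid
Product: 5 2,6-dimethyl-3-(triisopropylsilyloxy)benzoic acid, via triisopropylsilyl 2,6-dimethyl-3-(triisopropylsilyloxy)benzoate 4 (not isolated)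
Conditions: TIPSCl (2.3 equiv), imidazole, DMF, rt; then K2CO3, MeOH/THF/H2O, rt; aq HCl to pH 3–4
Reagents that add atoms: chlorotriisopropylsilane, CC(C)[Si](Cl)(C(C)C)C(C)C
Why: Silylation of phenol and acid, then selective solvolysis of the far more labile silyl ester (carboxylate is the better leaving group on silicon), leaves a base-robust, fluoride-labile aryl silyl ether that can later be removed in the presence of a diazoketone.

Step 4
Reactants: 5 2,6-dimethyl-3-(triisopropylsilyloxy)benzoic acid
Product: 6 [2,6-dimethyl-3-(triisopropylsilyloxy)phenyl]methanol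
Conditions: BH3·THF, THF, 0 °C to reflux; then H2O
Reagents that add atoms: none
Why: Borane reduces carboxylic acids through the acyloxyborane, also between two ortho methyl groups, and does not touch the aryl silyl ether.

Step 5
Reactants: 6 [2,6-dimethyl-3-(triisopropylsilyloxy)phenyl]methanol
Product: 7 2-(bromomethyl)-1,3-dimethyl-4-(triisopropylsilyloxy)benzene
Conditions: CBr4, PPh3, CH2Cl2, 0 °C
Reagents that add atoms: tetrabromomethane, BrC(Br)(Br)Br
Why: The Appel reaction converts the primary benzylic alcohol into the bromide under neutral conditions that spare the silyl ether.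

Step 6
Reactants: 8 (R)-4-benzyl-1,3-oxazolidin-2-one; 9 methyl 4-chloro-4-oxobutanoate
Product: 11 methyl 4-[(4R)-4-benzyl-2-oxo-1,3-oxazolidin-3-yl]-4-oxobutanoate, via N-lithio-(R)-4-benzyl-1,3-oxazolidin-2-one 10 (not isolated)
Conditions: n-BuLi, THF, −78 °C; then 9, −78 to 0 °C
Reagents that add atoms: n-butyllithium, [Li]CCCC (lithium in 10 only)
Why: N-Acylation of the lithiated oxazolidinone by an acid chloride is the standard entry to Evans imides, and the methyl ester is far less electrophilic than the acid chloride.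

Step 7
Reactants: 11 methyl 4-[(4R)-4-benzyl-2-oxo-1,3-oxazolidin-3-yl]-4-oxobutanoate; 7 2-(bromomethyl)-1,3-dimethyl-4-(triisopropylsilyloxy)benzene
Product: 13 methyl (3R)-4-[(4R)-4-benzyl-2-oxo-1,3-oxazolidin-3-yl]-3-{[2,6-dimethyl-3-(triisopropylsilyloxy)phenyl]methyl}-4-oxobutanoate, via sodium (Z)-enolate of the imide 12 (not isolated)
Conditions: NaHMDS, THF, −78 °C; then 7, −78 to −20 °C
Reagents that add atoms: sodium hexamethyldisilazide, [Na+].C[Si](C)(C)[N-][Si](C)(C)C (sodium in 12 only)
Why: Evans asymmetric alkylation, in which the base removes the more acidic imide α-proton (not the ester α-proton) to give the chelated Z-enolate, whose face opposite to the auxiliary benzyl group attacks the reactive benzylic bromide, forms C6–C7 and sets C7 as R.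

Step 8
Reactants: 13 methyl (3R)-4-[(4R)-4-benzyl-2-oxo-1,3-oxazolidin-3-yl]-3-{[2,6-dimethyl-3-(triisopropylsilyloxy)phenyl]methyl}-4-oxobutanoate
Product: 15 (2R)-2-{[2,6-dimethyl-3-(triisopropylsilyloxy)phenyl]methyl}-4-methoxy-4-oxobutanoic acid, via (2R)-2-{[2,6-dimethyl-3-(triisopropylsilyloxy)phenyl]methyl}-4-methoxy-4-oxobutaneperoxoic acid 14 (not isolated)
Conditions: LiOH, H2O2, THF/H2O, 0 °C; then aq Na2SO3; aq HCl
Reagents that add atoms: hydrogen peroxide, OO
Why: Hydroperoxide cleavage of an Evans imide attacks the exocyclic carbonyl even in hindered cases, is much faster at 0 °C than saponification of the methyl ester or loss of the aryl TIPS group, does not epimerize C7, and sulfite reduces the peracid to the acid.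

Step 9
Reactants: 15 (2R)-2-{[2,6-dimethyl-3-(triisopropylsilyloxy)phenyl]methyl}-4-methoxy-4-oxobutanoic acid; 16 (trimethylsilyl)diazomethane
Product: 18 methyl (3R)-5-diazo-3-{[2,6-dimethyl-3-(triisopropylsilyloxy)phenyl]methyl}-4-oxopentanoate, via isobutyl carbonic mixed anhydride of the acid 17 (not isolated)
Conditions: i-BuOCOCl, N-methylmorpholine, THF, −20 °C; then 16 (hexane solution), MeCN, 0 °C to rt; aq NaHCO3
Reagents that add atoms: isobutyl chloroformate, CC(C)COC(=O)Cl (atoms in 17 only)
Why: Arndt–Eistert-type acylation of (trimethylsilyl)diazomethane by a mixed carbonic anhydride forms C8–C9 and gives the terminal diazoketone after loss of silicon, under conditions that keep α-stereocentres intact.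

Step 10
Reactants: 18 methyl (3R)-5-diazo-3-{[2,6-dimethyl-3-(triisopropylsilyloxy)phenyl]methyl}-4-oxopentanoate
Product: 19 methyl (3R)-5-diazo-3-[(3-hydroxy-2,6-dimethylphenyl)methyl]-4-oxopentanoate
Conditions: TBAF, AcOH (1:1), THF, 0 °C
Reagents that add atoms: none
Why: Fluoride cleaves the aryl silyl ether rapidly, and the acetic acid buffer is too weak to protonate the diazoketone yet keeps the phenoxide from acting as a base on C7.

Step 11
Reactants: 19 methyl (3R)-5-diazo-3-[(3-hydroxy-2,6-dimethylphenyl)methyl]-4-oxopentanoate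
Product: 21 methyl 3,8-dioxo-13-noreudesma-1,4-dien-12-oate (7αH, 10β-methyl; 7R,10S), via α-ketodiazonium ion 20 (not isolated)
Conditions: slow addition of 19 in CH2Cl2 to CF3CO2H/CH2Cl2, −20 °C, high dilution, a few minutes; then cold aq NaHCO3
Reagents that add atoms: none
Why: Trifluoroacetic acid protonates the diazo carbon C9 to the α-ketodiazonium ion 20, whose primary carbon is displaced by the arene carbon C10 (para to the hydroxyl) with loss of N2, and loss of the phenolic proton from the hydroxyarenium ion gives the cross-conjugated dienone, which cannot rearomatize because C10 is quaternary. The closest known reaction type is the acid-promoted intramolecular alkylation of phenols by diazoketones (aryl participation) to cyclohexadienones. Ring B (C5–C6–C7–C8–C9–C10) closes in the Ar2-6 mode, a 6-exo-tet displacement at C9 in which the new six-membered ring contains the C5–C10 arene bond. The new stereocentre C10 is controlled by C7: the two ortho methyl groups hold the C6–C7 bond perpendicular to the arene, and in the chair-like closure the CH2CO2Me arm stays equatorial (anti to C5, away from C15), so that C9 reaches the α face and C14 becomes β. The step needs C10 over C5, oxygen, C4 and external nucleophiles: C5 is meta to the hydroxyl and not activated, O-alkylation is geometrically impossible, closure at C4 (wedged between oxygen and tether) is disfavoured as in all cyclizations of meta-oxygenated aryl tethers and would give the less stable linearly conjugated dienone, and slow addition to cold acid with a short contact time limits capture by trifluoroacetate or the ester carbonyl, dienone–phenol rearrangement and acid enolization at C7. The 10-epimer should be removed by chromatography at this stage, before any basic step, because epimerization at C7 would turn it into the enantiomer of 21.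

Step 12
Reactants: 21 methyl 3,8-dioxo-13-noreudesma-1,4-dien-12-oate
Product: 23 3-oxo-13-noreudesma-1,4-dien-12,8β-olide (cis-fused γ-lactone; 7αH, 8αH, 10β-methyl), via methyl 8β-hydroxy-3-oxo-13-noreudesma-1,4-dien-12-oate 22 (not isolated)
Conditions: NaBH4, MeOH/CH2Cl2, −40 to 0 °C; then cat. p-TsOH, CH2Cl2, rt
Reagents that add atoms: none
Why: Chemoselective borohydride reduction, in which the saturated C8 ketone reacts much faster than the cross-conjugated C4-methylated dienone, the axial 10β-methyl blocks the β (axial) trajectory so that hydride arrives from the α face to give the axial 8β-alcohol, and this cis γ-hydroxy ester lactonizes with a trace of acid.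

Step 13
Reactants: 23 3-oxo-13-noreudesma-1,4-dien-12,8β-olide
Product: 24 3-oxo-13-noreudesm-4-en-12,8β-olide
Conditions: H2 (1 atm), RhCl(PPh3)3 (cat.), toluene/EtOH, rt
Reagents that add atoms: none
Why: Homogeneous hydrogenation with Wilkinson's catalyst saturates the disubstituted Δ1 bond of 1,4-dien-3-ones and leaves the tetrasubstituted Δ4 bond, as is established for santonin-type and steroidal dienones.

Step 14
Reactants: 24 3-oxo-13-noreudesm-4-en-12,8β-olide
Product: 25 3β-hydroxy-13-noreudesm-4-en-12,8β-olide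
Conditions: NaBH4, CeCl3·7H2O, MeOH, −20 °C
Reagents that add atoms: none
Why: Luche 1,2-reduction, in which hydride adds axially from the α face of the ring-A half-chair, as in steroidal 4-en-3-ones, to give the equatorial 3β-allylic alcohol while the lactone is inert.

Step 15
Reactants: 25 3β-hydroxy-13-noreudesm-4-en-12,8β-olide
Product: 26 3β-(tert-butyldimethylsilyloxy)-13-noreudesm-4-en-12,8β-olide
Conditions: TBSCl, imidazole, DMF, rt
Reagents that add atoms: tert-butylchlorodimethylsilane, CC(C)(C)[Si](C)(C)Cl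
Why: Standard silylation masks O3 against the strong base and the hydroxide used later (which an angelate would not survive), removes its hydrogen-bond directing effect and adds bulk next to C4 for the oxygenation.

Step 16
Reactants: 26 3β-(tert-butyldimethylsilyloxy)-13-noreudesm-4-en-12,8β-olide
Product: 28 3β-(tert-butyldimethylsilyloxy)-5α-hydroxy-13-noreudesm-4(15)-en-12,8β-olide, via 3β-(tert-butyldimethylsilyloxy)-5α-hydroperoxy-13-noreudesm-4(15)-en-12,8β-olide 27 (not isolated)
Conditions: O2, tetraphenylporphyrin (cat.), visible light, CH2Cl2, 0 °C; then PPh3, 0 °C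
Reagents that add atoms: oxygen, O=O
Why: Schenck ene reaction, in which singlet oxygen attacks the electron-rich tetrasubstituted Δ4 bond from the α face opposite to the axial 10β-methyl, bonds to C5 away from the bulky C3 substituent (geminal selectivity) and takes a hydrogen from the freely rotating C15 methyl on the more crowded C15/C6 side (H6α lies near the olefin plane and is badly aligned), after which phosphine reduces the 5α-hydroperoxide with retention.

Step 17
Reactants: 28 3β-(tert-butyldimethylsilyloxy)-5α-hydroxy-13-noreudesm-4(15)-en-12,8β-olide; 29 N,N-dimethylmethyleneiminium iodide (Eschenmoser's salt)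
Product: 31 3β-(tert-butyldimethylsilyloxy)-13-(dimethylamino)-5α-hydroxyeudesm-4(15)-en-12,8β-olide (C11 epimers), via dilithium C5-alkoxide/C11–C12 lactone enolate 30 (not isolated)
Conditions: LDA (3 equiv), THF, −78 °C; then 29, −78 °C to rt; H2O
Reagents that add atoms: lithium diisopropylamide, [Li+].CC(C)[N-]C(C)C (lithium in 30 only)
Why: Mannich-type aminomethylation of the lactone enolate with Eschenmoser's salt brings in C13, the extra base only turns the tertiary alcohol into its alkoxide, C11 is the sole enolizable position, and its configuration does not matter.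

Step 18
Reactants: 31 3β-(tert-butyldimethylsilyloxy)-13-(dimethylamino)-5α-hydroxyeudesm-4(15)-en-12,8β-olide
Product: 33 3β-(tert-butyldimethylsilyloxy)-5α-hydroxyeudesma-4(15),11(13)-dien-12,8β-olide, via 13-(trimethylammonio) lactone iodide 32 (not isolated)
Conditions: MeI, THF, rt; then aq NaHCO3/EtOAc, rt
Reagents that add atoms: iodomethane, CI (atoms in 32 only)
Why: Quaternization followed by Hofmann-type E1cB loss of trimethylamine is the standard second half of the α-methylenation of γ-lactones and needs only bicarbonate.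

Step 19
Reactants: 33 3β-(tert-butyldimethylsilyloxy)-5α-hydroxyeudesma-4(15),11(13)-dien-12,8β-olide; 16 (trimethylsilyl)diazomethane
Product: 35 methyl 3β-(tert-butyldimethylsilyloxy)-5α,8β-dihydroxyeudesma-4(15),11(13)-dien-12-oate, via 3β-(tert-butyldimethylsilyloxy)-5α,8β-dihydroxyeudesma-4(15),11(13)-dien-12-oic acid 34 (not isolated)
Conditions: LiOH, THF/H2O, 0 °C to rt; cold aq HCl to pH 4–5, extraction at 0 °C; then 16, toluene/MeOH, 0 °C
Reagents that add atoms: lithium hydroxide, [Li+].[OH-]
Why: Saponification by acyl–oxygen cleavage keeps C8 intact and gives a hydroxy acid that can be handled in the cold because the axial 8β-hydroxyl is crowded by the syn-axial 10β-methyl, and immediate neutral O-methylation with (trimethylsilyl)diazomethane fixes the open form.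

Step 20
Reactants: 35 methyl 3β-(tert-butyldimethylsilyloxy)-5α,8β-dihydroxyeudesma-4(15),11(13)-dien-12-oate
Product: 36 methyl 8β-acetoxy-3β-(tert-butyldimethylsilyloxy)-5α-hydroxyeudesma-4(15),11(13)-dien-12-oate
Conditions: Ac2O, DMAP, pyridine, CH2Cl2, 0 °C to rt
Reagents that add atoms: acetic anhydride, CC(=O)OC(C)=O
Why: DMAP-catalysed acetylation acylates the secondary 8β-hydroxyl while the tertiary 5α-hydroxyl is too hindered to react, and capping O8 ends the risk of relactonization.

Step 21
Reactants: 36 methyl 8β-acetoxy-3β-(tert-butyldimethylsilyloxy)-5α-hydroxyeudesma-4(15),11(13)-dien-12-oate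
Product: 37 methyl 8β-acetoxy-3β,5α-dihydroxyeudesma-4(15),11(13)-dien-12-oate
Conditions: TBAF, AcOH (1:1), THF, rt
Reagents that add atoms: none
Why: Buffered fluoride removes the secondary allylic silyl ether without the basicity that would cleave the acetate and without the acidity that would ionize the tertiary allylic alcohol.

Step 22
Reactants: 37 methyl 8β-acetoxy-3β,5α-dihydroxyeudesma-4(15),11(13)-dien-12-oate; 38 angelic acid ((Z)-2-methylbut-2-enoic acid)
Product: 40 methyl 8β-acetoxy-3β-angeloyloxy-5α-hydroxyeudesma-4(15),11(13)-dien-12-oate (3S,5S,7R,8R,10R; CNP0179024.1), via angelic 2,4,6-trichlorobenzoic anhydride 39 (not isolated)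
Conditions: 38, 2,4,6-trichlorobenzoyl chloride, Et3N, toluene, rt; then 37, 80 °C
Reagents that add atoms: 2,4,6-trichlorobenzoyl chloride, O=C(Cl)c1c(Cl)cc(Cl)cc1Cl (atoms in 39 only)
Why: Yamaguchi-type esterification through the mixed anhydride without a nucleophilic catalyst is the established way to make angelates without Z-to-E isomerization to the tiglate, and only the secondary equatorial 3β-hydroxyl reacts because the tertiary 5α-hydroxyl is inert.

**Compound list**
1 | 2,6-dimethylbenzoic acid | Cc1cccc(C)c1C(=O)O | starting material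
2 | 3-bromo-2,6-dimethylbenzoic acid | Cc1ccc(Br)c(C)c1C(=O)O | intermediate
3 | 3-hydroxy-2,6-dimethylbenzoic acid | Cc1ccc(O)c(C)c1C(=O)O | intermediate
4 | triisopropylsilyl 2,6-dimethyl-3-(triisopropylsilyloxy)benzoate | Cc1ccc(O[Si](C(C)C)(C(C)C)C(C)C)c(C)c1C(=O)O[Si](C(C)C)(C(C)C)C(C)C | intermediate
5 | 2,6-dimethyl-3-(triisopropylsilyloxy)benzoic acid | Cc1ccc(O[Si](C(C)C)(C(C)C)C(C)C)c(C)c1C(=O)O | intermediate
6 | [2,6-dimethyl-3-(triisopropylsilyloxy)phenyl]methanol | Cc1ccc(O[Si](C(C)C)(C(C)C)C(C)C)c(C)c1CO | intermediate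
7 | 2-(bromomethyl)-1,3-dimethyl-4-(triisopropylsilyloxy)benzene | Cc1ccc(O[Si](C(C)C)(C(C)C)C(C)C)c(C)c1CBr | intermediate
8 | (R)-4-benzyl-1,3-oxazolidin-2-one | O=C1N[C@H](Cc2ccccc2)CO1 | starting material
9 | methyl 4-chloro-4-oxobutanoate | COC(=O)CCC(=O)Cl | starting material
10 | N-lithio-(R)-4-benzyl-1,3-oxazolidin-2-one | [Li+].O=C1[N-][C@H](Cc2ccccc2)CO1 | intermediate
11 | methyl 4-[(4R)-4-benzyl-2-oxo-1,3-oxazolidin-3-yl]-4-oxobutanoate | COC(=O)CCC(=O)N1[C@H](Cc2ccccc2)COC1=O | intermediate
12 | sodium (Z)-enolate of 11 | [Na+].COC(=O)C/C=C(\[O-])N1[C@H](Cc2ccccc2)COC1=O | intermediate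
13 | methyl (3R)-4-[(4R)-4-benzyl-2-oxo-1,3-oxazolidin-3-yl]-3-{[2,6-dimethyl-3-(triisopropylsilyloxy)phenyl]methyl}-4-oxobutanoate | COC(=O)C[C@@H](Cc1c(C)ccc(O[Si](C(C)C)(C(C)C)C(C)C)c1C)C(=O)N1[C@H](Cc2ccccc2)COC1=O | intermediate
14 | (2R)-2-{[2,6-dimethyl-3-(triisopropylsilyloxy)phenyl]methyl}-4-methoxy-4-oxobutaneperoxoic acid | COC(=O)C[C@@H](Cc1c(C)ccc(O[Si](C(C)C)(C(C)C)C(C)C)c1C)C(=O)OO | intermediate
15 | (2R)-2-{[2,6-dimethyl-3-(triisopropylsilyloxy)phenyl]methyl}-4-methoxy-4-oxobutanoic acid | COC(=O)C[C@@H](Cc1c(C)ccc(O[Si](C(C)C)(C(C)C)C(C)C)c1C)C(=O)O | intermediate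
16 | (trimethylsilyl)diazomethane | C[Si](C)(C)C=[N+]=[N-] | starting material
17 | isobutyl carbonic mixed anhydride of 15 | COC(=O)C[C@@H](Cc1c(C)ccc(O[Si](C(C)C)(C(C)C)C(C)C)c1C)C(=O)OC(=O)OCC(C)C | intermediate
18 | methyl (3R)-5-diazo-3-{[2,6-dimethyl-3-(triisopropylsilyloxy)phenyl]methyl}-4-oxopentanoate | COC(=O)C[C@@H](Cc1c(C)ccc(O[Si](C(C)C)(C(C)C)C(C)C)c1C)C(=O)C=[N+]=[N-] | intermediate
19 | methyl (3R)-5-diazo-3-[(3-hydroxy-2,6-dimethylphenyl)methyl]-4-oxopentanoate | COC(=O)C[C@@H](Cc1c(C)ccc(O)c1C)C(=O)C=[N+]=[N-] | intermediate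
20 | α-ketodiazonium ion from 19 (C9-protonated) | COC(=O)C[C@@H](Cc1c(C)ccc(O)c1C)C(=O)C[N+]#N | intermediate
21 | methyl 3,8-dioxo-13-noreudesma-1,4-dien-12-oate (7αH, 10β-methyl; 7R,10S) | COC(=O)C[C@H]1CC2=C(C)C(=O)C=C[C@]2(C)CC1=O | intermediate
22 | methyl 8β-hydroxy-3-oxo-13-noreudesma-1,4-dien-12-oate | COC(=O)C[C@H]1CC2=C(C)C(=O)C=C[C@]2(C)C[C@H]1O | intermediate
23 | 3-oxo-13-noreudesma-1,4-dien-12,8β-olide | O=C1C[C@H]2CC3=C(C)C(=O)C=C[C@]3(C)C[C@H]2O1 | intermediate
24 | 3-oxo-13-noreudesm-4-en-12,8β-olide | O=C1C[C@H]2CC3=C(C)C(=O)CC[C@]3(C)C[C@H]2O1 | intermediate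
25 | 3β-hydroxy-13-noreudesm-4-en-12,8β-olide | O=C1C[C@H]2CC3=C(C)[C@@H](O)CC[C@]3(C)C[C@H]2O1 | intermediate
26 | 3β-(tert-butyldimethylsilyloxy)-13-noreudesm-4-en-12,8β-olide | O=C1C[C@H]2CC3=C(C)[C@@H](O[Si](C)(C)C(C)(C)C)CC[C@]3(C)C[C@H]2O1 | intermediate
27 | 3β-(tert-butyldimethylsilyloxy)-5α-hydroperoxy-13-noreudesm-4(15)-en-12,8β-olide | O=C1C[C@H]2C[C@@]3(OO)C(=C)[C@@H](O[Si](C)(C)C(C)(C)C)CC[C@]3(C)C[C@H]2O1 | intermediate
28 | 3β-(tert-butyldimethylsilyloxy)-5α-hydroxy-13-noreudesm-4(15)-en-12,8β-olide | O=C1C[C@H]2C[C@@]3(O)C(=C)[C@@H](O[Si](C)(C)C(C)(C)C)CC[C@]3(C)C[C@H]2O1 | intermediate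
29 | N,N-dimethylmethyleneiminium iodide (Eschenmoser's salt) | C=[N+](C)C.[I-] | starting material
30 | dilithium C5-alkoxide/C11–C12 lactone enolate of 28 | [Li+].[Li+].[O-]C1=C[C@H]2C[C@@]3([O-])C(=C)[C@@H](O[Si](C)(C)C(C)(C)C)CC[C@]3(C)C[C@H]2O1 | intermediate
31 | 3β-(tert-butyldimethylsilyloxy)-13-(dimethylamino)-5α-hydroxyeudesm-4(15)-en-12,8β-olide (C11 epimers) | O=C1C(CN(C)C)[C@H]2C[C@@]3(O)C(=C)[C@@H](O[Si](C)(C)C(C)(C)C)CC[C@]3(C)C[C@H]2O1 | intermediate
32 | 13-(trimethylammonio) lactone iodide from 31 (C11 epimers) | O=C1C(C[N+](C)(C)C)[C@H]2C[C@@]3(O)C(=C)[C@@H](O[Si](C)(C)C(C)(C)C)CC[C@]3(C)C[C@H]2O1.[I-] | intermediate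
33 | 3β-(tert-butyldimethylsilyloxy)-5α-hydroxyeudesma-4(15),11(13)-dien-12,8β-olide | O=C1C(=C)[C@H]2C[C@@]3(O)C(=C)[C@@H](O[Si](C)(C)C(C)(C)C)CC[C@]3(C)C[C@H]2O1 | intermediate
34 | 3β-(tert-butyldimethylsilyloxy)-5α,8β-dihydroxyeudesma-4(15),11(13)-dien-12-oic acid | C=C(C(=O)O)[C@H]1C[C@@]2(O)C(=C)[C@@H](O[Si](C)(C)C(C)(C)C)CC[C@]2(C)C[C@H]1O | intermediate
35 | methyl 3β-(tert-butyldimethylsilyloxy)-5α,8β-dihydroxyeudesma-4(15),11(13)-dien-12-oate | C=C(C(=O)OC)[C@H]1C[C@@]2(O)C(=C)[C@@H](O[Si](C)(C)C(C)(C)C)CC[C@]2(C)C[C@H]1O | intermediate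
36 | methyl 8β-acetoxy-3β-(tert-butyldimethylsilyloxy)-5α-hydroxyeudesma-4(15),11(13)-dien-12-oate | C=C(C(=O)OC)[C@H]1C[C@@]2(O)C(=C)[C@@H](O[Si](C)(C)C(C)(C)C)CC[C@]2(C)C[C@H]1OC(C)=O | intermediate
37 | methyl 8β-acetoxy-3β,5α-dihydroxyeudesma-4(15),11(13)-dien-12-oate | C=C(C(=O)OC)[C@H]1C[C@@]2(O)C(=C)[C@@H](O)CC[C@]2(C)C[C@H]1OC(C)=O | intermediate
38 | angelic acid, (Z)-2-methylbut-2-enoic acid | C/C=C(/C)C(=O)O | starting material
39 | angelic 2,4,6-trichlorobenzoic anhydride | C/C=C(/C)C(=O)OC(=O)c1c(Cl)cc(Cl)cc1Cl | intermediate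
40 | methyl 8β-acetoxy-3β-angeloyloxy-5α-hydroxyeudesma-4(15),11(13)-dien-12-oate (3S,5S,7R,8R,10R; CNP0179024.1) | C=C(C(=O)OC)[C@H]1C[C@@]2(O)C(=C)[C@@H](OC(=O)/C(C)=C\C)CC[C@]2(C)C[C@H]1OC(C)=O | target

**Step count**
Total step count: 22.
Longest linear sequence: 21 (steps 1–5 and 7–22; step 6 is the one-step side branch).

**Steps most likely to fail**

1. Step 11.
- Risk: the diazonium ion may be intercepted by trifluoroacetate or by the ester carbonyl before the arene reacts. Closure may compete at C4. Discrimination between the two arene faces may be weak.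
- Fallback: this sets out from 19 and keeps the C9–C10 disconnection, but makes the arene the strong partner.
- HBr in Et2O at 0 °C converts the diazoketone into methyl (3R)-5-bromo-3-[(3-hydroxy-2,6-dimethylphenyl)methyl]-4-oxopentanoate F1.
- Exactly one equivalent of KOt-Bu in t-BuOH/THF at high dilution then deprotonates only the phenol. The phenoxide closes ring B by anionic aryl participation (intramolecular para-C-alkylation, again Ar2-6, with no external nucleophile present).
- The fallback comes back to the route at 21.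

2. Step 16.
- Risk: hydrogen may be abstracted from C3 (its axial α-hydrogen lies on the attacked face) or from C6 instead of from C15. Part of the attack may occur on the β face.
- Fallback: this sets out from 26.
- mCPBA/NaHCO3 in CH2Cl2 at 0 °C, with no free hydroxyl to direct it, should epoxidize opposite to the 10β-methyl to give 3β-(tert-butyldimethylsilyloxy)-4α,5α-epoxy-13-noreudesman-12,8β-olide F2.
- Diethylaluminium 2,2,6,6-tetramethylpiperidide (from LiTMP and Et2AlCl) in toluene at 0 °C then effects the syn-elimination type epoxide-to-allylic-alcohol isomerization. It takes the least hindered proton (C15) and breaks C4–O, while the lactone is at most enolized reversibly.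
- The fallback comes back to the route at 28.

3. Step 19.
- Risk: the open form may relactonize during acidification, during esterification, or during the slow acetylation of the crowded axial hydroxyl in step 20. Hydroxide may also add in conjugate fashion to the methylene lactone.
- Fallback: this sets out from 33 and removes the electrophilic C12 carbonyl while O8 is capped.
- DIBAL-H (CH2Cl2, −78 to 0 °C) gives 3β-(tert-butyldimethylsilyloxy)eudesma-4(15),11(13)-diene-5α,8β,12-triol F3.
- TESCl/imidazole at −20 °C silylates only the primary allylic hydroxyl, giving the 12-O-triethylsilyl ether F4.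
- Ac2O/DMAP gives the 8β-acetate F5.
- PPTS/MeOH removes the primary TES ether beside the secondary TBS ether, giving the 12-alcohol F6.
- MnO2 gives the enal F7, and Pinnick oxidation gives the acrylic acid F8.
- Esterification with 16 brings the fallback back to the route at 36.

**Further compounds**
F1 | step 11 | methyl (3R)-5-bromo-3-[(3-hydroxy-2,6-dimethylphenyl)methyl]-4-oxopentanoate | COC(=O)C[C@@H](Cc1c(C)ccc(O)c1C)C(=O)CBr
F2 | step 16 | 3β-(tert-butyldimethylsilyloxy)-4α,5α-epoxy-13-noreudesman-12,8β-olide | O=C1C[C@H]2C[C@@]34O[C@]3(C)[C@@H](O[Si](C)(C)C(C)(C)C)CC[C@]4(C)C[C@H]2O1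
F3 | step 19 | 3β-(tert-butyldimethylsilyloxy)eudesma-4(15),11(13)-diene-5α,8β,12-triol | C=C(CO)[C@H]1C[C@@]2(O)C(=C)[C@@H](O[Si](C)(C)C(C)(C)C)CC[C@]2(C)C[C@H]1O
F4 | step 19 | 3β-(tert-butyldimethylsilyloxy)-12-(triethylsilyloxy)eudesma-4(15),11(13)-diene-5α,8β-diol | C=C(CO[Si](CC)(CC)CC)[C@H]1C[C@@]2(O)C(=C)[C@@H](O[Si](C)(C)C(C)(C)C)CC[C@]2(C)C[C@H]1O
F5 | step 19 | 8β-acetoxy-3β-(tert-butyldimethylsilyloxy)-12-(triethylsilyloxy)eudesma-4(15),11(13)-dien-5α-ol | C=C(CO[Si](CC)(CC)CC)[C@H]1C[C@@]2(O)C(=C)[C@@H](O[Si](C)(C)C(C)(C)C)CC[C@]2(C)C[C@H]1OC(C)=O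
F6 | step 19 | 8β-acetoxy-3β-(tert-butyldimethylsilyloxy)eudesma-4(15),11(13)-diene-5α,12-diol | C=C(CO)[C@H]1C[C@@]2(O)C(=C)[C@@H](O[Si](C)(C)C(C)(C)C)CC[C@]2(C)C[C@H]1OC(C)=O
F7 | step 19 | 8β-acetoxy-3β-(tert-butyldimethylsilyloxy)-5α-hydroxyeudesma-4(15),11(13)-dien-12-al | C=C(C=O)[C@H]1C[C@@]2(O)C(=C)[C@@H](O[Si](C)(C)C(C)(C)C)CC[C@]2(C)C[C@H]1OC(C)=O
F8 | step 19 | 8β-acetoxy-3β-(tert-butyldimethylsilyloxy)-5α-hydroxyeudesma-4(15),11(13)-dien-12-oic acid | C=C(C(=O)O)[C@H]1C[C@@]2(O)C(=C)[C@@H](O[Si](C)(C)C(C)(C)C)CC[C@]2(C)C[C@H]1OC(C)=O
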